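Ring B is grown onto the finished ester instead of being esterified. Its C3–C6 segment (H, aroyloxy, H, CH3) is the C3–C6 diene of 4-O-acylated triacetic acid lactone. C1 (CO2Me) and C2 (O) are the two carbons of a 3-alkoxypropiolate. One cycloaddition with loss of CO2 forms C2–C3 and C1–C6, aromatises ring B and converts a pyrone enol ester into the hindered depside ester. The precursor is 6-methyl-2-pyron-4-yl 3-chloro-2,4-dimethoxy-6-methylbenzoate. The ring A ortho oxygen travels as a methyl ether, so ring A comes from a symmetric chloroarene without regiochemical choice. A single BCl3 treatment finally frees both chelated phenols.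

Key step: step 6

Remark: ring B is numbered C1 (bearing CO2Me) to C6 (bearing CH3), and ring A C1′ (bearing the acyl carbon) to C6′ (bearing CH3). The target has no stereocentre. The only stereocentres on the route are the transient bridgeheads of 14. Compounds 1, 8 and 11 (11 as a solution in hexanes) are taken as commercial.

Step 1
Reactants: 1 1,3-dimethoxy-5-methylbenzene (3,5-dimethoxytoluene)
Product: 3 2-chloro-1,3-dimethoxy-5-methylbenzene, via aryllithium 2 (not isolated)
Conditions: n-BuLi, THF, 0 °C to rt; then C2Cl6, −78 °C to rt
Reagents that add atoms: hexachloroethane, ClC(Cl)(Cl)C(Cl)(Cl)Cl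
Why: Directed ortho-metalation removes the C–H flanked and coordinated by both methoxy groups, and the aryllithium takes chlorine from C2Cl6 by halophilic attack, which places Cl exactly between the two oxygens.

Step 2
Reactants: 3 2-chloro-1,3-dimethoxy-5-methylbenzene
Product: 4 2-bromo-4-chloro-3,5-dimethoxy-1-methylbenzene
Conditions: NBS (1 equiv), MeCN, 0 °C to rt, dark
Reagents that add atoms: N-bromosuccinimide, O=C1CCC(=O)N1Br
Why: In this electrophilic aromatic bromination the two open positions of 3 are equivalent by symmetry, each para to one methoxy group and ortho to the other, so only one monobromide can form, and polar, dark conditions suppress benzylic bromination.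

Step 3
Reactants: 4 2-bromo-4-chloro-3,5-dimethoxy-1-methylbenzene
Product: 7 3-chloro-2,4-dimethoxy-6-methylbenzoic acid, via aryllithium 5 (not isolated), via lithium carboxylate 6 (not isolated)
Conditions: n-BuLi, THF, −78 °C; CO2 (dry gas), −78 °C to rt; then 1 M HCl
Reagents that add atoms: carbon dioxide, O=C=O
Why: Bromine–lithium exchange at −78 °C is far faster than any attack on the aryl chloride, which sits meta to the carbanion and cannot give an aryne, and carboxylation then fixes the acid at the carbon that bore bromine.

Step 4
Reactants: 7 3-chloro-2,4-dimethoxy-6-methylbenzoic acid; 8 4-hydroxy-6-methyl-2H-pyran-2-one (triacetic acid lactone)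
Product: 10 6-methyl-2-oxo-2H-pyran-4-yl 3-chloro-2,4-dimethoxy-6-methylbenzoate, via acid chloride 9 (not isolated)
Conditions: (COCl)2, Me2NCHO (cat.), CH2Cl2, 0 °C to rt, evaporate; then 8, Et3N, CH2Cl2, 0 °C to rt (no DMAP)
Reagents that add atoms: none
Why: After Vilsmeier-type acid chloride formation, which the methyl ethers tolerate, the triethylammonium pyronate is O-acylated kinetically at the 4-oxygen of the vinylogous acid, and leaving out nucleophilic catalysts avoids the Fries-type shift of the acyl group to C3.

Step 5
Reactants: 11 ethoxyacetylene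
Product: 13 methyl 3-ethoxyprop-2-ynoate (methyl 3-ethoxypropiolate), via lithium ethoxyacetylide 12 (not isolated)
Conditions: n-BuLi, THF, −78 °C; inverse addition to ClCO2Me (excess), THF, −78 °C; pH 7 buffer, distillation with bath below 40 °C
Reagents that add atoms: methyl chloroformate, COC(=O)Cl
Why: This is the acylation of a lithium acetylide with a chloroformate, where inverse addition keeps the acetylide from adding to the electrophilic product and the neutral, cold work-up spares the ynol ether.

Step 6
Reactants: 10 6-methyl-2-oxo-2H-pyran-4-yl 3-chloro-2,4-dimethoxy-6-methylbenzoate; 13 methyl 3-ethoxyprop-2-ynoate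
Product: 15 methyl 4-[(3-chloro-2,4-dimethoxy-6-methylbenzoyl)oxy]-2-ethoxy-6-methylbenzoate, via bridged lactone 14 (not isolated)
Conditions: 13 (3 equiv), dry CH2Cl2, 13 kbar, 50 °C; then 1 bar, toluene, 70 °C
Reagents that add atoms: none
Why: The pyrone diene C3=C4–C5=C6 and the alkyne should combine in a concerted but strongly asynchronous [4+2] cycloaddition to the 2-oxabicyclo[2.2.2]octa-5,7-dien-3-one 14, which expels CO2 by retro-[4+2] and thereby becomes benzene ring B with the aryl ester already on C4. The closest known reaction type is the Diels–Alder/decarboxylation of 2-pyrones with alkynes, established for propiolates and acetylenedicarboxylates on the electron-poor side and for ynamines on the electron-rich side, so each polar half of 13 has a counterpart. Ring B is closed by an intermolecular two-bond [4+2] annulation that forms C2–C3 and C1–C6 in one event, not by cyclisation of a chain. The two bridgehead stereocentres of 14 arise as a racemate, are fixed relative to each other by the bicycle and disappear on aromatisation, so no stereocontrol is required. The step needs regioselectivity: the ester-bearing alkyne carbon, made nucleophilic by the ethoxy donor, must bond to the electrophilic δ-carbon C6 of the pyrone and the ethoxy-bearing, electrophilic carbon to the nucleophilic C3, a pairing that both frontier-orbital combinations favour. Pressure replaces heat because the cycloaddition has a strongly negative activation volume whereas the retro-ene loss of ethene from an ethyl ynol ether, which sets in near 100 °C, does not, and the di-ortho-substituted aroyl group shields the activated enol ester from acyl transfer.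

Step 7
Reactants: 15 methyl 4-[(3-chloro-2,4-dimethoxy-6-methylbenzoyl)oxy]-2-ethoxy-6-methylbenzoate
Product: 17 methyl 4-[(3-chloro-2-hydroxy-4-methoxy-6-methylbenzoyl)oxy]-2-hydroxy-6-methylbenzoate (target CNP0146021.0), via bis(dichloroboryl) ether 16 (not isolated)
Conditions: BCl3 (5 equiv), CH2Cl2, −78 to 0 °C; then ice-cold 1 M HCl
Reagents that add atoms: none
Why: In this chelation-directed ether cleavage boron binds each ester carbonyl together with its ortho alkoxy oxygen (C2′ OMe, C2 OEt) and chloride removes the alkyl group, whereas the C4′ methoxy group has no carbonyl neighbour and, like both esters and the aryl chloride, should persist at or below 0 °C.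

Compound list
1 | 1,3-dimethoxy-5-methylbenzene (3,5-dimethoxytoluene) | COc1cc(C)cc(OC)c1 | starting material
2 | (2,6-dimethoxy-4-methylphenyl)lithium | [Li]c1c(OC)cc(C)cc1OC | intermediate
3 | 2-chloro-1,3-dimethoxy-5-methylbenzene | COc1cc(C)cc(OC)c1Cl | intermediate
4 | 2-bromo-4-chloro-3,5-dimethoxy-1-methylbenzene | Cc1cc(OC)c(Cl)c(OC)c1Br | intermediate
5 | (3-chloro-2,4-dimethoxy-6-methylphenyl)lithium | Cc1cc(OC)c(Cl)c(OC)c1[Li] | intermediate
6 | lithium 3-chloro-2,4-dimethoxy-6-methylbenzoate | Cc1cc(OC)c(Cl)c(OC)c1C(=O)[O-].[Li+] | intermediate
7 | 3-chloro-2,4-dimethoxy-6-methylbenzoic acid | Cc1cc(OC)c(Cl)c(OC)c1C(=O)O | intermediate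
8 | 4-hydroxy-6-methyl-2H-pyran-2-one (triacetic acid lactone) | Cc1cc(O)cc(=O)o1 | starting material
9 | 3-chloro-2,4-dimethoxy-6-methylbenzoyl chloride | Cc1cc(OC)c(Cl)c(OC)c1C(=O)Cl | intermediate
10 | 6-methyl-2-oxo-2H-pyran-4-yl 3-chloro-2,4-dimethoxy-6-methylbenzoate | Cc1cc(OC(=O)c2c(C)cc(OC)c(Cl)c2OC)cc(=O)o1 | intermediate
11 | ethoxyacetylene (ethoxyethyne) | CCOC#C | starting material
12 | lithium ethoxyacetylide | CCOC#C[Li] | intermediate
13 | methyl 3-ethoxyprop-2-ynoate | CCOC#CC(=O)OC | intermediate
14 | methyl 8-[(3-chloro-2,4-dimethoxy-6-methylbenzoyl)oxy]-5-ethoxy-1-methyl-3-oxo-2-oxabicyclo[2.2.2]octa-5,7-diene-6-carboxylate (racemic, one enantiomer drawn) | C[C@@]12OC(=O)[C@@H](C(OC(=O)c3c(C)cc(OC)c(Cl)c3OC)=C1)C(OCC)=C2C(=O)OC | intermediate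
15 | methyl 4-[(3-chloro-2,4-dimethoxy-6-methylbenzoyl)oxy]-2-ethoxy-6-methylbenzoate | CCOc1cc(OC(=O)c2c(C)cc(OC)c(Cl)c2OC)cc(C)c1C(=O)OC | intermediate
16 | bis(dichloroboryl) ether of the target (O–BCl2 on C2 and on C2′) | COC(=O)c1c(C)cc(OC(=O)c2c(C)cc(OC)c(Cl)c2OB(Cl)Cl)cc1OB(Cl)Cl | intermediate
17 | methyl 4-[(3-chloro-2-hydroxy-4-methoxy-6-methylbenzoyl)oxy]-2-hydroxy-6-methylbenzoate | COC(=O)c1c(C)cc(OC(=O)c2c(C)cc(OC)c(Cl)c2O)cc1O | target

Total step count: 7. Longest linear sequence: 6 (steps 1, 2, 3, 4, 6, 7); step 5 is a one-step side branch.

Steps most likely to fail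

Step 6. The donor and the acceptor on 13 offset each other. Cycloaddition may therefore stay too slow below the temperature at which the ynol ether fragments or oligomerises, and slow acyl transfer from the enol ester may take over. The fallback gives up the pyrone and uses classical depside esterification. It sets out from 7 and comes back at 17. Acid 7 is condensed with commercial methyl 2,4-dihydroxy-6-methylbenzoate (methyl orsellinate, COC(=O)c1c(C)cc(O)cc1O) using (CF3CO)2O in toluene at rt. Only the C4 hydroxyl should react, because the C2 hydroxyl is hydrogen-bonded to the ester. This gives methyl 4-[(3-chloro-2,4-dimethoxy-6-methylbenzoyl)oxy]-2-hydroxy-6-methylbenzoate F1. BCl3 in CH2Cl2 at −78 to 0 °C then removes the chelated C2′ methyl group to give 17.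

Step 7. Sluggish cleavage of the ethyl ether may call for temperatures at which site selectivity erodes, so that the C4′ methoxy group or the methyl ester is attacked as well. The fallback replaces selective cleavage by exhaustive cleavage followed by selective re-methylation. It sets out from 15 and comes back at 17. BBr3 in CH2Cl2 at −78 to 0 °C removes all three aryl alkyl ethers to give methyl 4-[(3-chloro-2,4-dihydroxy-6-methylbenzoyl)oxy]-2-hydroxy-6-methylbenzoate F2. The C4′ hydroxyl is the only phenol not hydrogen-bonded to a carbonyl and is the most acidic one because it stands next to chlorine. It is methylated with Me3SiCHN2 (1 equiv) in toluene–MeOH at 0 °C to give 17.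

Step 4. Acyl transfer from the di-ortho-substituted acid chloride to the weakly nucleophilic pyronate may be slow. Prolonged exposure to base would then allow migration of the acyl group from oxygen to C3, or hydrolysis. The fallback is a neutral, amine-free acyl transfer driven by Si–F bond formation. It sets out from 7 and 8 and comes back at 10. Acid 7 is converted with cyanuric fluoride and pyridine in CH2Cl2 into 3-chloro-2,4-dimethoxy-6-methylbenzoyl fluoride F3, whose small leaving group eases attack at the hindered carbonyl. Pyrone 8 is silylated with (Me3Si)2NH at reflux to 6-methyl-4-(trimethylsilyloxy)-2H-pyran-2-one F4. The two are combined in MeCN with catalytic n-Bu4N[Ph3SiF2]. This is the known fluoride-catalysed O-acylation of silyl enol ethers by acyl fluorides, and it should deliver 10.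

Further compounds
F1 | step 6 | methyl 4-[(3-chloro-2,4-dimethoxy-6-methylbenzoyl)oxy]-2-hydroxy-6-methylbenzoate | COC(=O)c1c(C)cc(OC(=O)c2c(C)cc(OC)c(Cl)c2OC)cc1O
F2 | step 7 | methyl 4-[(3-chloro-2,4-dihydroxy-6-methylbenzoyl)oxy]-2-hydroxy-6-methylbenzoate | COC(=O)c1c(C)cc(OC(=O)c2c(C)cc(O)c(Cl)c2O)cc1O
F3 | step 4 | 3-chloro-2,4-dimethoxy-6-methylbenzoyl fluoride | Cc1cc(OC)c(Cl)c(OC)c1C(F)=O
F4 | step 4 | 6-methyl-4-(trimethylsilyloxy)-2H-pyran-2-one | Cc1cc(O[Si](C)(C)C)cc(=O)o1
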